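An easy sum comes first: at the last reading of Thursday's run, starting material and target add up to 100%, so within the scatter the readings show no loss of material to a third species.

common to all: starting material 0.50 M
- Thursday's: second substrate 1 M; capture agent 0.050 M; free catalyst 5 mM; the very flask that is asked about, followed so far
- Tuesday's: second substrate 1 M; capture agent 0.050 M; free catalyst 2.5 mM; run made earlier
- flask: second substrate 1.00 M; capture agent 0.0500 M; free catalyst 5.0 mM; time 6.0 d
- Thursday's (time / d: target / %, starting material / %): 0.417: 11.2, 88.9; 1.25: 12.9, 87.1; 2.50: 12.0, 87.7; 4.00: 12.8, 87.4
- Tuesday's (time / h: target / %, starting material / %): 4.00: 4.3, 95.2; 10.0: 6.2, 94.5; 20.0: 5.1, 93.2; 30.0: 5.9, 94.4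

(readings scatter by 0.5 percentage points)
- delta: change nothing and wait 12 d more
- gamma: at 6.0 d add starting material, 50.0% of the amount charged, then wait 12 d
- beta: at 6.0 d add free catalyst, 100% of the amount charged, then wait 12 d
1. target, in percent of the starting material first charged, at 6.0 d
2. the option that brings most further target ("none" if no option brings more than 2 percentage points) (delta / gamma / beta / none)
3. target present, in percent of the starting material first charged, after delta
4. target present, in percent of the starting material first charged, after beta
- target is meant together with its idle complex
- what is added takes up no volume worth counting
- what was read earlier has a scatter of 0.5 percentage points, one standard deviation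
- on the list of suspects stand: catalyst intermediate A -> free catalyst + target; target + free catalyst <-> isomer of the product + free catalyst; catalyst intermediate B -> free catalyst + second product; second substrate + free catalyst <-> catalyst intermediate B; catalyst intermediate B + capture agent -> trapped intermediate; starting material + free catalyst <-> catalyst intermediate A; free catalyst + target <-> idle complex

Both runs stand still with most of the starting material unconverted. An equilibrium is the first thought, but the plateau, the mean of the last three readings, is 12.6% in Thursday's run and 5.73% in Tuesday's, and it follows the catalyst charge. The better quantity is the turnover budget (a turnover number), the target standing per catalyst charged once the catalyst has stopped working. It reads 12.6 for Thursday's run and 11.5 for Tuesday's, close, given a scatter of 0.5 percentage points per reading on Tuesday's smaller plateau.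

So the flask is expected near 12.6% at its asked time. The objection is a slow creep, but Thursday's target moves by −0.1 points between the second and last readings, which lies within the scatter. Neither waiting nor added starting material is therefore expected to bring target from a catalyst that has stopped working.

Fresh catalyst equal to the charge should, as a first answer, repeat the budget and add 12.6%. The objection is that the second batch meets a changed flask. If catalyst is lost through catalyst intermediate B and the capture agent, target per lost catalyst goes as [starting material]/([second substrate][capture agent]). Putting the first answer back, Thursday's starting material reads 87.4% on the plateau, and each lost catalyst takes one capture agent. Comparing mid-batch values for both batches, with [second substrate] unread and held at its charge, gives a gain of 12 points, hence 24.6% after beta.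

The forecast gives 12.5% (11.9% to 13%), 12.5% (11.9% to 13.5%) after delta and 24% (21.5% to 26%) after beta, somewhat below this reckoning, chooses beta, and says “Waiting therefore gives nothing”.

The flask gives 12.1% at its asked time, 12.1% after delta and 23.5% after beta. The gains are 0 points for delta, 0 points for gamma and 11 points for beta, so the choice is beta.

    catalyst intermediate A → free catalyst + target (k = 11.4 h⁻¹)
    target + free catalyst ⇌ isomer of the product + free catalyst, rate k2*[free catalyst]*[target] forward; the back reaction follows from the equilibrium constant (K = 1.50, k = 19.7 M⁻¹ h⁻¹)
    catalyst intermediate B → free catalyst + second product (k = 22.4 h⁻¹)
    second substrate + free catalyst ⇌ catalyst intermediate B (K = 1.98 M⁻¹, k = 32.5 M⁻¹ h⁻¹)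
    catalyst intermediate B + capture agent → trapped intermediate (k = 19.4 M⁻¹ h⁻¹)
    starting material + free catalyst ⇌ catalyst intermediate A (K = 4.79 M⁻¹, k = 30.4 M⁻¹ h⁻¹)
    free catalyst + target ⇌ idle complex, settled at all times (K = 1.21 M⁻¹)

In this flask the budget comes to 12.1 for the first batch and 11.4 for the fresh catalyst, against 12.2 reckoned for the fresh catalyst. The capture step is the largest single effect on this flask's target: without it the same flask gives 40.1% instead of 12.1%. The budget taken as inverse to [second substrate], the other charges held, puts a neighbour flask charged with 1.7 M of second substrate at 7.39%, and that neighbour gives 7.33%.

(The earlier runs and the new flask are calculated on assumed constants; noise was put on by code.)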